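**Retrosynthetic overview**

1. Target ⇐ Yamaguchi angeloylation of the 3‑hydroxy‑2‑ketone, which is obtained enantiopure by an acyl‑transfer kinetic resolution.
2. 3‑Hydroxy‑2‑ketone ⇐ bicyclic 4‑methyl‑3‑en‑2‑one: one Me2CuLi addition completes the C4 gem‑dimethyl group and gives the C2–C3 enolate, which Rubottom oxidation converts into C3–O.
3. Bicyclic enone ⇐ IBX ⇐ closure of ring B (C9–C10) by superacid cation–olefin cyclization of a monocyclic ring A alcohol carrying the (E)‑umbelliferyloxypentenyl chain.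
4. Ring A monocycle ⇐ Birch dearomatization of a 4‑alkyl‑3,5‑dimethylanisole (anisole carbon becomes C2, the two arene methyls become the C4 and C10 methyls); aryl–chain bond ⇐ B‑alkyl Suzuki coupling.
5. Ring order: ring A comes from the benzene ring, ring B is closed second.

Assumption: bromoarene 1 and dienol 2 are taken as catalogue compounds; racemic intermediates are drawn as the enantiomer that is carried on.

Ring atoms are numbered as in drimane (ring A: C1–C5, C10; ring B: C5–C10; C11 on C9).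

**Step 1**
Reactants: 1 4-bromo-3,5-dimethylanisole; 2 (2E)-3-methylpenta-2,4-dien-1-ol
Product: 4 (2E)-5-(4-methoxy-2,6-dimethylphenyl)-3-methylpent-2-en-1-ol, via alkylborane 3 (not isolated)
Conditions: 2, 9-BBN (2.2 equiv), THF, 0 °C to rt; then 1, Pd(OAc)2 (3 mol%), 2-dicyclohexylphosphino-2′,6′-dimethoxybiphenyl (SPhos, 6 mol%), aq K3PO4, 65 °C
Reagents that add atoms: none
Why: 9-BBN hydroborates only the monosubstituted terminal alkene of the diene (anti-Markovnikov, the free OH being masked in situ as its borinate) and the primary alkylborane undergoes B-alkyl Suzuki–Miyaura coupling with the di-ortho-substituted aryl bromide, leaving the (E)-trisubstituted alkene untouched and creating no stereocentre.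

**Step 2**
Reactants: 4 (2E)-5-(4-methoxy-2,6-dimethylphenyl)-3-methylpent-2-en-1-ol
Product: 7 3,5-dimethyl-4-[(3E)-5-hydroxy-3-methylpent-3-en-1-yl]cyclohex-3-en-1-ol (racemic epimer mixture), via dihydroanisole 5 (not isolated), via unconjugated ketone 6 (not isolated)
Conditions: Li, NH3/THF, t-BuOH, −78 to −33 °C; NH4Cl; then (CO2H)2 (cat.), THF/H2O, 0 °C; then NaHCO3, NaBH4, MeOH, 0 °C
Reagents that add atoms: water (O)
Why: Birch reduction of the anisole protonates an unsubstituted ortho carbon and the para-related methyl-bearing carbon, leaving the enol ether (future C2 carbonyl) and the tetrasubstituted C5=C10 alkene that later starts ring B, while the isolated trisubstituted alkene and the allylic alkoxide survive; oxalic acid hydrolysis gives the unconjugated ketone and NaBH4 the alcohol, whose C2 and C4 stereocentres (racemic epimers) are destroyed again in steps 5 and 6.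

**Step 3**
Reactants: 7 3,5-dimethyl-4-[(3E)-5-hydroxy-3-methylpent-3-en-1-yl]cyclohex-3-en-1-ol; 8 umbelliferone (7-hydroxycoumarin)
Product: 9 7-{[(2E)-5-(4-hydroxy-2,6-dimethylcyclohex-1-en-1-yl)-3-methylpent-2-en-1-yl]oxy}-2H-chromen-2-one (racemic epimer mixture)
Conditions: PPh3, DIAD, THF, −20 to 0 °C
Reagents that add atoms: none
Why: Mitsunobu etherification, in which the primary allylic alcohol is activated far faster than the ring secondary alcohol and umbelliferone (pKa about 7.8) is an ideal pronucleophile, so the aryl ether forms by SN2 at the CH2 group without stereochemical consequence.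

**Step 4**
Reactants: 9 monocyclic umbelliferyl ether alcohol
Product: 10 rac-11-(2-oxo-2H-chromen-7-yloxy)-14-nordrim-7-en-2-ol (C5, C9, C10 relative configuration as in the target; C2 and C4 epimers)
Conditions: FSO3H (8 equiv), i-PrNO2, −78 °C, 30 min; Et3N
Reagents that add atoms: none
Why: Superacid cation–olefin cyclization of a monocyclic terpenoid alcohol (Vlad type, as for monocyclofarnesol to drimenol): protonation of the tetrasubstituted ring alkene at C5 gives the tertiary C10 cation, which C9 of the (E)-alkene captures through a chair transition state (CH2OAr equatorial, CH3-10 axial, H-5 trans to CH3-10), the C8 cation then loses H-7, and the hydroxyl and coumarin carbonyl are held as unreactive oxonium ions; the product is racemic.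

**Step 5**
Reactants: 10 rac-11-(2-oxo-2H-chromen-7-yloxy)-14-nordrim-7-en-2-ol
Product: 12 rac-11-(2-oxo-2H-chromen-7-yloxy)-14-nordrima-3,7-dien-2-one, via saturated ketone 11 (not isolated)
Conditions: IBX (4 equiv), DMSO, 80 °C
Reagents that add atoms: none
Why: IBX oxidises the secondary alcohol to the ketone and then dehydrogenates it (Nicolaou IBX desaturation); only the C3–C4 bond can be desaturated because C10 carries no hydrogen, so the C2 and C4 stereocentres vanish and a single racemic enone results.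

**Step 6**
Reactants: 12 rac-11-(2-oxo-2H-chromen-7-yloxy)-14-nordrima-3,7-dien-2-one
Product: 13 rac-2-(trimethylsilyloxy)-11-(2-oxo-2H-chromen-7-yloxy)drima-2,7-diene
Conditions: Me2CuLi (2.5 equiv, from MeLi and CuBr·SMe2), TMSCl (5 equiv), THF, −78 °C; Et3N
Reagents that add atoms: lithium dimethylcuprate ([Li+].C[Cu-]C); chlorotrimethylsilane (C[Si](C)(C)Cl)
Why: TMSCl-accelerated conjugate addition of Me2CuLi to the β-methyl enone (as in isophorone to 3,3,5,5-tetramethylcyclohexanone) completes the C4 gem-dimethyl group and traps the enolate regiospecifically as the C2–C3 silyl enol ether, the ketone enone reacting much faster at −78 °C than the electron-rich 7-alkoxycoumarin lactone.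

**Step 7**
Reactants: 13 rac-2-(trimethylsilyloxy)-11-(2-oxo-2H-chromen-7-yloxy)drima-2,7-diene
Product: 16 rac-3-hydroxy-11-(2-oxo-2H-chromen-7-yloxy)drim-7-en-2-one (3-OH equatorial, relative configuration of the target), via silyloxy epoxide 14 (not isolated), via axial ketol 15 (not isolated)
Conditions: DMDO (1.05 equiv), acetone/CH2Cl2, −78 °C; 10% aq citric acid, THF, 0 °C; then DBU (0.3 equiv), toluene, 40 °C, Ar
Reagents that add atoms: dimethyldioxirane (CC1(C)OO1)
Why: Rubottom oxidation, in which DMDO epoxidises the electron-rich silyl enol ether (much faster than the trisubstituted alkene) from the face opposite the two axial methyl groups, acid opens the silyloxy epoxide to the axial 3-hydroxy ketone, and DBU equilibrates this α-ketol through its enediol to the more stable equatorial 3-hydroxy-2-ketone (the 2-oxo isomer is favoured because it removes the 1,3-diaxial interactions at C2).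

**Step 8**
Reactants: 16 rac-3-hydroxy-11-(2-oxo-2H-chromen-7-yloxy)drim-7-en-2-one
Product: 17 (3S,5S,9R,10R)-3-hydroxy-11-(2-oxo-2H-chromen-7-yloxy)drim-7-en-2-one (recovered unreacted enantiomer)
Conditions: (R)-benzotetramisole [(R)-2-phenyl-2,3-dihydroimidazo[2,1-b][1,3]benzothiazole] (5 mol%), (i-PrCO)2O (0.6 equiv), i-Pr2NEt, CHCl3, 0 °C, to about 55–60% conversion
Reagents that add atoms: none
Why: Acylative kinetic resolution with a chiral isothiourea acyl-transfer catalyst (Birman–Shiina type; the hydroxyl sits between a carbonyl and a quaternary carbon as in pantolactone, a known good substrate class), in which the mirror-image ketol is esterified faster and the wanted enantiomer is recovered in high ee, the catalyst antipode being fixed in a test run.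

**Step 9**
Reactants: 17 (3S,5S,9R,10R)-3-hydroxy-11-(2-oxo-2H-chromen-7-yloxy)drim-7-en-2-one; 18 angelic acid [(2Z)-2-methylbut-2-enoic acid]
Product: 20 CNP0111364.1 [(3S,5S,9R,10R)-2-oxo-11-(2-oxo-2H-chromen-7-yloxy)drim-7-en-3-yl (2Z)-2-methylbut-2-enoate], via mixed anhydride 19 (not isolated)
Conditions: 18, 2,4,6-trichlorobenzoyl chloride, Et3N, toluene, rt; then 17, DMAP, 75 °C
Reagents that add atoms: none
Why: Yamaguchi esterification through the angelic 2,4,6-trichlorobenzoic mixed anhydride and DMAP acylates the hindered secondary alcohol without Z to E (angelate to tiglate) isomerisation and without touching C3, which keeps its configuration.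

**Compound list**

1 | 4-bromo-3,5-dimethylanisole | COc1cc(C)c(Br)c(C)c1 | starting material
2 | (2E)-3-methylpenta-2,4-dien-1-ol | C=C/C(C)=C/CO | starting material
3 | B-alkyl-9-BBN adduct of 2 with O-(9-BBN) borinate | C/C(CCB1C2CCCC1CCC2)=C\COB1C2CCCC1CCC2 | intermediate
4 | (2E)-5-(4-methoxy-2,6-dimethylphenyl)-3-methylpent-2-en-1-ol | COc1cc(C)c(CC/C(C)=C/CO)c(C)c1 | intermediate
5 | (2E)-5-(4-methoxy-2,6-dimethylcyclohexa-1,4-dien-1-yl)-3-methylpent-2-en-1-ol (racemic) | COC1=CC(C)C(CC/C(C)=C/CO)=C(C)C1 | intermediate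
6 | 3,5-dimethyl-4-[(3E)-5-hydroxy-3-methylpent-3-en-1-yl]cyclohex-3-en-1-one (racemic) | O=C1CC(C)C(CC/C(C)=C/CO)=C(C)C1 | intermediate
7 | 3,5-dimethyl-4-[(3E)-5-hydroxy-3-methylpent-3-en-1-yl]cyclohex-3-en-1-ol (racemic, epimers) | OC1CC(C)C(CC/C(C)=C/CO)=C(C)C1 | intermediate
8 | umbelliferone (7-hydroxy-2H-chromen-2-one) | O=c1ccc2ccc(O)cc2o1 | starting material
9 | 7-{[(2E)-5-(4-hydroxy-2,6-dimethylcyclohex-1-en-1-yl)-3-methylpent-2-en-1-yl]oxy}-2H-chromen-2-one (racemic, epimers) | OC1CC(C)C(CC/C(C)=C/COc2ccc3ccc(=O)oc3c2)=C(C)C1 | intermediate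
10 | rac-11-(2-oxo-2H-chromen-7-yloxy)-14-nordrim-7-en-2-ol (trans-fused; CH2OAr cis to CH3-10; C2/C4 epimers) | C1C(O)C[C@@]2(C)[C@H](COc3ccc4ccc(=O)oc4c3)C(C)=CC[C@@H]2C1C | intermediate
11 | rac-11-(2-oxo-2H-chromen-7-yloxy)-14-nordrim-7-en-2-one | C1C(=O)C[C@@]2(C)[C@H](COc3ccc4ccc(=O)oc4c3)C(C)=CC[C@@H]2C1C | intermediate
12 | rac-11-(2-oxo-2H-chromen-7-yloxy)-14-nordrima-3,7-dien-2-one | C=1C(=O)C[C@@]2(C)[C@H](COc3ccc4ccc(=O)oc4c3)C(C)=CC[C@@H]2C=1C | intermediate
13 | rac-2-(trimethylsilyloxy)-11-(2-oxo-2H-chromen-7-yloxy)drima-2,7-diene | C1=C(O[Si](C)(C)C)C[C@@]2(C)[C@H](COc3ccc4ccc(=O)oc4c3)C(C)=CC[C@@H]2C1(C)C | intermediate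
14 | rac-2,3-epoxy-2-(trimethylsilyloxy)-11-(2-oxo-2H-chromen-7-yloxy)drim-7-ene (epoxide anti to the axial methyls) | [C@H]12O[C@@]1(O[Si](C)(C)C)C[C@@]3(C)[C@H](COc4ccc5ccc(=O)oc5c4)C(C)=CC[C@@H]3C2(C)C | intermediate
15 | rac-3-epi-3-hydroxy-11-(2-oxo-2H-chromen-7-yloxy)drim-7-en-2-one (3-OH axial) | O[C@H]1C(=O)C[C@@]2(C)[C@H](COc3ccc4ccc(=O)oc4c3)C(C)=CC[C@@H]2C1(C)C | intermediate
16 | rac-3-hydroxy-11-(2-oxo-2H-chromen-7-yloxy)drim-7-en-2-one (3-OH equatorial) | O[C@@H]1C(=O)C[C@@]2(C)[C@H](COc3ccc4ccc(=O)oc4c3)C(C)=CC[C@@H]2C1(C)C | intermediate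
17 | (3S,5S,9R,10R)-3-hydroxy-11-(2-oxo-2H-chromen-7-yloxy)drim-7-en-2-one | O[C@@H]1C(=O)C[C@@]2(C)[C@H](COc3ccc4ccc(=O)oc4c3)C(C)=CC[C@@H]2C1(C)C | intermediate
18 | angelic acid [(2Z)-2-methylbut-2-enoic acid] | C/C=C(/C)C(=O)O | starting material
19 | angelic 2,4,6-trichlorobenzoic anhydride | C/C=C(/C)C(=O)OC(=O)c1c(Cl)cc(Cl)cc1Cl | intermediate
20 | CNP0111364.1, (3S,5S,9R,10R)-2-oxo-11-(2-oxo-2H-chromen-7-yloxy)drim-7-en-3-yl angelate | C/C=C(/C)C(=O)O[C@@H]1C(=O)C[C@@]2(C)[C@H](COc3ccc4ccc(=O)oc4c3)C(C)=CC[C@@H]2C1(C)C | target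

**Step count**

Total steps: 9. Longest linear sequence: 9 steps (from 1 or 2 to 20).

**Three steps most likely to fail, each with a fallback**

Step 4 (superacid ring closure in the presence of the allyl aryl ether; control of ring fusion and C9). The fallback sets out from 9 and changes the ring-closing mode to a Lewis-acid enone–olefin cyclization. Dess–Martin periodinane gives the β,γ-unsaturated ketone F1. MeAlCl2 (2.5 equiv, CH2Cl2, −78 to −30 °C) conjugates it to the enone F2 and closes ring B at the activated C10, giving ketone 11 together with its C5 epimer F3. The route is rejoined at 11 (IBX desaturation of step 5); there F3 gives the C5-epimeric enone F4, which DBU epimerises at the γ-position (C5) to 12.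

Step 6 (organocopper addition to a hindered enone while the coumarin is present). The fallback sets out from 7 and brings the coumarin in only after the methyl group. AcCl and 2,4,6-collidine at −78 °C acetylate the primary allylic hydroxyl to the monoacetate F5. FSO3H as in step 4 cyclises it to the bicyclic hydroxy acetate F6. IBX oxidises this through the ketone acetate F7 to the enone acetate F8. Me2CuLi/TMSCl gives the silyl enol ether acetate F9. The Rubottom sequence (silyloxy epoxide F10, axial ketol acetate F11, DBU) gives the equatorial ketol acetate F12. K2CO3/MeOH removes the acetate to give the diol F13. Its primary hydroxyl is etherified with 8 (PBu3, 1,1′-(azodicarbonyl)dipiperidine, toluene, 60 °C; the α-ketol hydroxyl is neopentylic and inert), which comes back to the route at 16.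

Step 8 (kinetic resolution of a hindered α-ketol). The fallback sets out from 16 and uses classical resolution through diastereomers. Esterification with (S)-2-methoxy-2-phenylacetic acid (DCC, DMAP) gives the diastereomeric esters F14 (from the wanted enantiomer) and F15 (from its mirror image). They are separated by chromatography or crystallisation, and F14 is cleaved with K2CO3/MeOH to come back at 17.

**Further compounds**

F1 | step 4 | 7-{[(2E)-5-(2,6-dimethyl-4-oxocyclohex-1-en-1-yl)-3-methylpent-2-en-1-yl]oxy}-2H-chromen-2-one | O=C1CC(C)C(CC/C(C)=C/COc2ccc3ccc(=O)oc3c2)=C(C)C1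
F2 | step 4 | 7-{[(2E)-5-(2,6-dimethyl-4-oxocyclohex-2-en-1-yl)-3-methylpent-2-en-1-yl]oxy}-2H-chromen-2-one | O=C1C=C(C)C(CC/C(C)=C/COc2ccc3ccc(=O)oc3c2)C(C)C1
F3 | step 4 | C5 epimer of 11 (cis-fused ketone) | C1C(=O)C[C@@]2(C)[C@H](COc3ccc4ccc(=O)oc4c3)C(C)=CC[C@H]2C1C
F4 | step 4 | C5 epimer of 12 (cis-fused enone) | C=1C(=O)C[C@@]2(C)[C@H](COc3ccc4ccc(=O)oc4c3)C(C)=CC[C@H]2C=1C
F5 | step 6 | (2E)-5-(4-hydroxy-2,6-dimethylcyclohex-1-en-1-yl)-3-methylpent-2-en-1-yl acetate | OC1CC(C)C(CC/C(C)=C/COC(C)=O)=C(C)C1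
F6 | step 6 | rac-2-hydroxy-14-nordrim-7-en-11-yl acetate | C1C(O)C[C@@]2(C)[C@H](COC(C)=O)C(C)=CC[C@@H]2C1C
F7 | step 6 | rac-2-oxo-14-nordrim-7-en-11-yl acetate | C1C(=O)C[C@@]2(C)[C@H](COC(C)=O)C(C)=CC[C@@H]2C1C
F8 | step 6 | rac-2-oxo-14-nordrima-3,7-dien-11-yl acetate | C=1C(=O)C[C@@]2(C)[C@H](COC(C)=O)C(C)=CC[C@@H]2C=1C
F9 | step 6 | rac-2-(trimethylsilyloxy)drima-2,7-dien-11-yl acetate | C1=C(O[Si](C)(C)C)C[C@@]2(C)[C@H](COC(C)=O)C(C)=CC[C@@H]2C1(C)C
F10 | step 6 | rac-2,3-epoxy-2-(trimethylsilyloxy)drim-7-en-11-yl acetate | [C@H]12O[C@@]1(O[Si](C)(C)C)C[C@@]3(C)[C@H](COC(C)=O)C(C)=CC[C@@H]3C2(C)C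
F11 | step 6 | rac-3-epi-3-hydroxy-2-oxodrim-7-en-11-yl acetate (3-OH axial) | O[C@H]1C(=O)C[C@@]2(C)[C@H](COC(C)=O)C(C)=CC[C@@H]2C1(C)C
F12 | step 6 | rac-3-hydroxy-2-oxodrim-7-en-11-yl acetate (3-OH equatorial) | O[C@@H]1C(=O)C[C@@]2(C)[C@H](COC(C)=O)C(C)=CC[C@@H]2C1(C)C
F13 | step 6 | rac-3,11-dihydroxydrim-7-en-2-one | O[C@@H]1C(=O)C[C@@]2(C)[C@H](CO)C(C)=CC[C@@H]2C1(C)C
F14 | step 8 | (S)-2-methoxy-2-phenylacetate of 17 | CO[C@H](C(=O)O[C@@H]1C(=O)C[C@@]2(C)[C@H](COc3ccc4ccc(=O)oc4c3)C(C)=CC[C@@H]2C1(C)C)c1ccccc1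
F15 | step 8 | (S)-2-methoxy-2-phenylacetate of the mirror image of 17 | CO[C@H](C(=O)O[C@H]1C(=O)C[C@]2(C)[C@@H](COc3ccc4ccc(=O)oc4c3)C(C)=CC[C@H]2C1(C)C)c1ccccc1
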